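The route rests on cutting ring B at C1'–C2' and C3'–C4'. Ring B carries ether oxygens on the meta carbons C1' (aryloxy) and C5' (methoxy), with C6'–H between them and C4'–H beyond. This strip is the C6–C5–C4–C3 diene of a 6-aryloxy-4-methoxy-2-pyranone, and the adjacent C2' ester and C3' acyl carbons are the two carbons of an ynoate whose ketone is masked as a dimethyl ketal. A thermal Diels–Alder reaction followed by loss of CO2 makes both C–C bonds and the benzene ring with its complete substitution pattern in one operation, the diaryl ether already being in place. The precursor pyranone carries benzyl-protected ring A on its C6 oxygen.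

Key step: step 10

Remark: the target has no stereocentre. Ring B is numbered C1' (aryloxy carbon), C2' (ester), C3' (pentanoyl), C4' (H), C5' (methoxy), C6' (H). Step 5 consumes two molecules of malonyl dichloride for each pyranone formed.

Step 1
Reactants: 1 olivetol
Product: 2 1,3-bis(benzyloxy)-5-pentylbenzene
Conditions: BnBr (2.3 equiv), K2CO3, DMF, 60 °C
Reagents that add atoms: benzyl bromide, BrCc1ccccc1
Why: Williamson ether synthesis, in which both phenoxides are alkylated by the reactive benzylic bromide and the polar aprotic solvent favours O- over C-alkylation.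

Step 2
Reactants: 2 1,3-bis(benzyloxy)-5-pentylbenzene
Product: 3 1,5-bis(benzyloxy)-2,4-dibromo-3-pentylbenzene
Conditions: NBS (2.1 equiv), MeCN, 0 to 20 °C, dark
Reagents that add atoms: N-bromosuccinimide, O=C1CCC(=O)N1Br
Why: Electrophilic aromatic bromination, in which each position flanking the pentyl chain is para to one benzyloxy group and ortho to the other and is preferred over the position between the two benzyloxy groups, as in 3,5-dialkoxytoluenes, so the symmetrical dibromide should form.

Step 3
Reactants: 3 1,5-bis(benzyloxy)-2,4-dibromo-3-pentylbenzene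
Product: 5 benzyl 4,6-bis(benzyloxy)-3-bromo-2-pentylbenzoate, via aryllithium 4 (not isolated)
Conditions: n-BuLi (1.0 equiv), THF, −78 °C; then cannulated into ClCO2Bn (1.5 equiv), THF, −78 to 0 °C
Reagents that add atoms: benzyl chloroformate, O=C(Cl)OCc1ccccc1
Why: Lithium–bromine exchange followed by acylation, in which the two bromines are equivalent, the electron-rich aryllithium resists a second exchange, and inverse addition plus the two ortho substituents of the product ester prevent over-addition.

Step 4
Reactants: 5 benzyl 4,6-bis(benzyloxy)-3-bromo-2-pentylbenzoate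
Product: 7 benzyl 4,6-bis(benzyloxy)-3-hydroxy-2-pentylbenzoate, via pinacol boronate 6 (not isolated)
Conditions: Pd(OAc)2 (5 mol %), SPhos (10 mol %), B2pin2, KOAc, 1,4-dioxane, 100 °C; then 30 % H2O2, aq. NaOH, THF, 0 °C
Reagents that add atoms: hydrogen peroxide, OO
Why: Miyaura borylation with a bulky biarylphosphine tolerates a bromide with two ortho substituents, and oxidation of the aryl boronate (aryl shift from boron to oxygen) gives the phenol at the same carbon, the doubly ortho-substituted benzyl ester being too hindered to saponify at 0 °C.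

Step 5
Reactants: 8 malonyl dichloride (two molecules combine)
Product: 11 6-chloro-4-hydroxy-2H-pyran-2-one, via pyranone-3-carbonyl chloride 9 (not isolated), via pyranone-3-carboxylic acid 10 (not isolated)
Conditions: neat, 20 °C, 4 d (HCl vented); volatiles removed in vacuo; crude solid in 1,4-dioxane, H2O (1.0 equiv based on 9), 20 °C; then 80 °C until CO2 evolution stops
Reagents that add atoms: malonyl dichloride (a second molecule of 8), O=C(Cl)CC(=O)Cl
Why: Self-condensation of two molecules of malonyl dichloride with loss of two HCl (formally a (4+2) dimerisation of chlorocarbonylketene) is a known behaviour that gives the pyranone acid chloride 9, whose exocyclic acyl chloride hydrolyses faster than the vinylogous C6–Cl, and the resulting acid 10, a cyclic beta-keto acid, decarboxylates on gentle warming, the oxygen brought in by water leaving again in CO2.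

Step 6
Reactants: 11 6-chloro-4-hydroxy-2H-pyran-2-one
Product: 12 6-chloro-4-methoxy-2H-pyran-2-one
Conditions: Me2SO4 (1.3 equiv), K2CO3, acetone, 0 to 20 °C
Reagents that add atoms: dimethyl sulfate, COS(=O)(=O)OC
Why: O-Alkylation of the acidic 4-hydroxy-2-pyranone (a vinylogous carboxylic acid) with dimethyl sulfate and carbonate is the standard way to 4-methoxy-2-pyranones, and the enolate form keeps C6–Cl unreactive until methylation has occurred.

Step 7
Reactants: 7 benzyl 4,6-bis(benzyloxy)-3-hydroxy-2-pentylbenzoate; 12 6-chloro-4-methoxy-2H-pyran-2-one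
Product: 13 benzyl 4,6-bis(benzyloxy)-3-[(4-methoxy-6-oxo-6H-pyran-2-yl)oxy]-2-pentylbenzoate
Conditions: Cs2CO3 (1.2 equiv), MeCN, 0 to 20 °C
Reagents that add atoms: none
Why: Addition–elimination (nucleophilic vinylic substitution) of the phenoxide at C6, the delta position of the dienyl lactone that also bears the leaving group, as halo-2-pyranones undergo with heteroatom nucleophiles; attack at the lactone carbonyl instead would open the ring to an ester ketene that can reclose to the same 6-aryloxy pyranone.

Step 8
Reactants: 14 trimethyl orthovalerate; 15 ethynylmagnesium bromide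
Product: 16 3,3-dimethoxyhept-1-yne
Conditions: 15 (2.5 equiv, 0.5 M in THF), toluene, 65 °C; then ice-water
Reagents that add atoms: none
Why: Substitution of one alkoxy group of an orthoester by a Grignard reagent (Bodroux–Chichibabin type), in which magnesium-assisted ionisation gives a dialkoxycarbenium ion that the acetylide captures, while excess reagent limits double alkynylation.

Step 9
Reactants: 16 3,3-dimethoxyhept-1-yne
Product: 18 methyl 4,4-dimethoxyoct-2-ynoate, via lithium acetylide 17 (not isolated)
Conditions: n-BuLi (1.05 equiv), THF, −78 °C; then ClCO2Me, −78 to 0 °C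
Reagents that add atoms: methyl chloroformate, COC(=O)Cl
Why: Deprotonation of the terminal alkyne and C-acylation of the lithium acetylide with a chloroformate is the standard synthesis of 2-ynoates, and the ketal is inert to base.

Step 10
Reactants: 13 benzyl 4,6-bis(benzyloxy)-3-[(4-methoxy-6-oxo-6H-pyran-2-yl)oxy]-2-pentylbenzoate; 18 methyl 4,4-dimethoxyoct-2-ynoate
Product: 20 benzyl 4,6-bis(benzyloxy)-3-[3-(1,1-dimethoxypentyl)-5-methoxy-2-(methoxycarbonyl)phenoxy]-2-pentylbenzoate, via bicyclic lactone 19 (not isolated)
Conditions: 18 (3 equiv), o-xylene, 2,6-lutidine (0.2 equiv), 150 °C, sealed tube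
Reagents that add atoms: none
Why: The 2-pyranone acts as an electron-rich diene through C3=C4–C5=C6 and adds thermally to the ynoate in a concerted, asynchronous (4+2) cycloaddition, after which the bridged lactone 19 expels CO2 (lactone carbon C2 and ring oxygen O1) by retro-(4+2) reaction and the new ring aromatises. The closest known reaction type is the Diels–Alder/decarboxylation of 4-methoxy-2-pyranones with acetylenic esters to methoxybenzoates. Ring B is closed by intermolecular (4+2) annulation, the bonds C6–C2 of 18 (ester-bearing carbon) and C3–C3 of 18 (ketal-bearing carbon) forming in the same event. No stereocentre survives, because the two bridgehead centres of 19 are racemic and are erased on aromatisation. The step needs regioselectivity, and the substrate secures it: the 4-methoxy group, the ring oxygen and the 6-aryloxy group all raise the HOMO coefficient at C3, which therefore bonds to the alkyne carbon beta to the ester (largest LUMO coefficient), placing the ester next to the aryloxy carbon and para to methoxy. The ketal is non-conjugating, so the ester alone polarises the alkyne, and even if the ketal loses methanol to an enol ether on heating, step 11 converges on the same ketone.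

Step 11
Reactants: 20 benzyl 4,6-bis(benzyloxy)-3-[3-(1,1-dimethoxypentyl)-5-methoxy-2-(methoxycarbonyl)phenoxy]-2-pentylbenzoate
Product: 21 benzyl 4,6-bis(benzyloxy)-3-[5-methoxy-2-(methoxycarbonyl)-3-pentanoylphenoxy]-2-pentylbenzoate
Conditions: 1 M aq. HCl, THF, 20 °C
Reagents that add atoms: water, O
Why: Acid-catalysed ketal hydrolysis through a benzylic oxocarbenium ion is fast at room temperature, conditions that leave the benzyl ethers, both esters and the diaryl ether untouched.

Step 12
Reactants: 21 benzyl 4,6-bis(benzyloxy)-3-[5-methoxy-2-(methoxycarbonyl)-3-pentanoylphenoxy]-2-pentylbenzoate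
Product: 22 4,6-dihydroxy-3-[5-methoxy-2-(methoxycarbonyl)-3-pentanoylphenoxy]-2-pentylbenzoic acid
Conditions: H2 (1 atm), Pd/C (10 %), EtOAc, 20 °C, stopped after uptake of 3 equiv
Reagents that add atoms: none
Why: Hydrogenolysis of the two benzyl ethers and the benzyl ester over palladium on carbon under neutral conditions should outpace reduction of the hindered, ester-flanked aryl ketone, and placing it last keeps the decarboxylation-prone dihydroxybenzoic acid away from acid and heat.

Compound list
1 | olivetol (5-pentylbenzene-1,3-diol) | CCCCCc1cc(O)cc(O)c1 | starting material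
2 | 1,3-bis(benzyloxy)-5-pentylbenzene | CCCCCc1cc(OCc2ccccc2)cc(OCc2ccccc2)c1 | intermediate
3 | 1,5-bis(benzyloxy)-2,4-dibromo-3-pentylbenzene | CCCCCc1c(Br)c(OCc2ccccc2)cc(OCc2ccccc2)c1Br | intermediate
4 | [4,6-bis(benzyloxy)-3-bromo-2-pentylphenyl]lithium | [Li]c1c(CCCCC)c(Br)c(OCc2ccccc2)cc1OCc1ccccc1 | intermediate
5 | benzyl 4,6-bis(benzyloxy)-3-bromo-2-pentylbenzoate | CCCCCc1c(Br)c(OCc2ccccc2)cc(OCc2ccccc2)c1C(=O)OCc1ccccc1 | intermediate
6 | benzyl 4,6-bis(benzyloxy)-2-pentyl-3-(4,4,5,5-tetramethyl-1,3,2-dioxaborolan-2-yl)benzoate | CCCCCc1c(B2OC(C)(C)C(C)(C)O2)c(OCc2ccccc2)cc(OCc2ccccc2)c1C(=O)OCc1ccccc1 | intermediate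
7 | benzyl 4,6-bis(benzyloxy)-3-hydroxy-2-pentylbenzoate (ring A phenol) | CCCCCc1c(O)c(OCc2ccccc2)cc(OCc2ccccc2)c1C(=O)OCc1ccccc1 | intermediate
8 | malonyl dichloride | O=C(Cl)CC(=O)Cl | starting material
9 | 6-chloro-4-hydroxy-2-oxo-2H-pyran-3-carbonyl chloride | O=C(Cl)C1=C(O)C=C(Cl)OC1=O | intermediate
10 | 6-chloro-4-hydroxy-2-oxo-2H-pyran-3-carboxylic acid | O=C(O)C1=C(O)C=C(Cl)OC1=O | intermediate
11 | 6-chloro-4-hydroxy-2H-pyran-2-one | O=C1C=C(O)C=C(Cl)O1 | intermediate
12 | 6-chloro-4-methoxy-2H-pyran-2-one | COC1=CC(=O)OC(Cl)=C1 | intermediate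
13 | benzyl 4,6-bis(benzyloxy)-3-[(4-methoxy-6-oxo-6H-pyran-2-yl)oxy]-2-pentylbenzoate (the 6-aryloxy-4-methoxy-2H-pyran-2-one) | COC1=CC(=O)OC(Oc2c(CCCCC)c(C(=O)OCc3ccccc3)c(OCc3ccccc3)cc2OCc2ccccc2)=C1 | intermediate
14 | trimethyl orthovalerate (1,1,1-trimethoxypentane) | CCCCC(OC)(OC)OC | starting material
15 | ethynylmagnesium bromide | C#C[Mg]Br | starting material
16 | 3,3-dimethoxyhept-1-yne | CCCCC(OC)(OC)C#C | intermediate
17 | (3,3-dimethoxyhept-1-yn-1-yl)lithium | CCCCC(OC)(OC)C#C[Li] | intermediate
18 | methyl 4,4-dimethoxyoct-2-ynoate | CCCCC(OC)(OC)C#CC(=O)OC | intermediate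
19 | methyl 1-aryloxy-5-(1,1-dimethoxypentyl)-8-methoxy-3-oxo-2-oxabicyclo[2.2.2]octa-5,7-diene-6-carboxylate (aryl = ring A of 7; racemic, both bridgehead centres transient) | O=C1OC2(Oc3c(CCCCC)c(C(=O)OCc4ccccc4)c(OCc4ccccc4)cc3OCc3ccccc3)C=C(OC)C1C(C(OC)(OC)CCCC)=C2C(=O)OC | intermediate
20 | benzyl 4,6-bis(benzyloxy)-3-[3-(1,1-dimethoxypentyl)-5-methoxy-2-(methoxycarbonyl)phenoxy]-2-pentylbenzoate | CCCCCc1c(Oc2cc(OC)cc(C(OC)(OC)CCCC)c2C(=O)OC)c(OCc2ccccc2)cc(OCc2ccccc2)c1C(=O)OCc1ccccc1 | intermediate
21 | benzyl 4,6-bis(benzyloxy)-3-[5-methoxy-2-(methoxycarbonyl)-3-pentanoylphenoxy]-2-pentylbenzoate | CCCCCc1c(Oc2cc(OC)cc(C(=O)CCCC)c2C(=O)OC)c(OCc2ccccc2)cc(OCc2ccccc2)c1C(=O)OCc1ccccc1 | intermediate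
22 | 4,6-dihydroxy-3-[5-methoxy-2-(methoxycarbonyl)-3-pentanoylphenoxy]-2-pentylbenzoic acid | CCCCCc1c(Oc2cc(OC)cc(C(=O)CCCC)c2C(=O)OC)c(O)cc(O)c1C(=O)O | target

Total step count: 12. Longest linear sequence: 8 steps (steps 1, 2, 3, 4, 7, 10, 11, 12).

Steps most likely to fail

1. Step 10. The cycloaddition of a disubstituted ynoate shielded by a quaternary ketal carbon may be slow enough that thermal breakdown of the aryloxypyranone, loss of methanol from the ketal or leakage of regiochemistry competes.
Fallback: set out from 13 and return at 21. Compound 13 would be heated with dimethyl acetylenedicarboxylate, a symmetrical and much more reactive dienophile (toluene, 110 °C). The bicyclic adduct dimethyl 1-aryloxy-8-methoxy-3-oxo-2-oxabicyclo[2.2.2]octa-5,7-diene-5,6-dicarboxylate F1 should lose CO2 to give benzyl 4,6-bis(benzyloxy)-3-[5-methoxy-2,3-bis(methoxycarbonyl)phenoxy]-2-pentylbenzoate F2, with no regiochemical question. LiOH (1 equiv, THF/H2O, 0 °C) should cleave only the ester that has a single ortho neighbour and is not para to methoxy, giving 3-[4,6-bis(benzyloxy)-3-(benzyloxycarbonyl)-2-pentylphenoxy]-5-methoxy-2-(methoxycarbonyl)benzoic acid F3. EtSH, EDC and DMAP (CH2Cl2) would convert this to the S-ethyl thioester benzyl 4,6-bis(benzyloxy)-3-{3-[(ethylsulfanyl)carbonyl]-5-methoxy-2-(methoxycarbonyl)phenoxy}-2-pentylbenzoate F4. Fukuyama coupling with n-BuZnBr and catalytic PdCl2(PPh3)2 would then install the butyl ketone and give 21 directly, so step 11 is skipped.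

2. Step 7. Attack of a phenoxide flanked by pentyl and benzyloxy groups may be sluggish, while base-induced ring opening or hydrolysis of the chloropyranone consumes the electrophile.
Fallback: set out from 7 and 12 and return at 13. The uncatalysed addition–elimination would be replaced by a metal-catalysed C–O cross-coupling: Pd2(dba)3, 2-di-tert-butylphosphino-2',4',6'-triisopropylbiphenyl, K3PO4, toluene, 80 °C. Zerovalent palladium inserts into C6–Cl, as in cross-couplings at that position of chloropyranones, and C–O reductive elimination from the hindered aryloxide complex is driven by the bulky ligand. This fallback makes no new compound (none F0).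

3. Step 8. Ionisation of the orthoester may be slow, and disproportionation of the ethynyl Grignard reagent on heating would lead to double alkynylation of acetylene.
Fallback: set out from 15 and return at 16. Ethynylmagnesium bromide 15 would be acylated with N-methoxy-N-methylpentanamide (THF, 0 °C), the chelated tetrahedral intermediate stopping at the ketone stage, to give hept-1-yn-3-one F5. Ketalisation with methoxytrimethylsilane (2.2 equiv) and catalytic trimethylsilyl triflate (CH2Cl2, −78 °C) avoids conjugate addition of methanol and should give 16.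

Further compounds
F1 | step 10 | dimethyl 1-aryloxy-8-methoxy-3-oxo-2-oxabicyclo[2.2.2]octa-5,7-diene-5,6-dicarboxylate (aryl = ring A of 7; racemic, not isolated) | O=C1OC2(Oc3c(CCCCC)c(C(=O)OCc4ccccc4)c(OCc4ccccc4)cc3OCc3ccccc3)C=C(OC)C1C(C(=O)OC)=C2C(=O)OC
F2 | step 10 | benzyl 4,6-bis(benzyloxy)-3-[5-methoxy-2,3-bis(methoxycarbonyl)phenoxy]-2-pentylbenzoate | CCCCCc1c(Oc2cc(OC)cc(C(=O)OC)c2C(=O)OC)c(OCc2ccccc2)cc(OCc2ccccc2)c1C(=O)OCc1ccccc1
F3 | step 10 | 3-[4,6-bis(benzyloxy)-3-(benzyloxycarbonyl)-2-pentylphenoxy]-5-methoxy-2-(methoxycarbonyl)benzoic acid | CCCCCc1c(Oc2cc(OC)cc(C(=O)O)c2C(=O)OC)c(OCc2ccccc2)cc(OCc2ccccc2)c1C(=O)OCc1ccccc1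
F4 | step 10 | benzyl 4,6-bis(benzyloxy)-3-{3-[(ethylsulfanyl)carbonyl]-5-methoxy-2-(methoxycarbonyl)phenoxy}-2-pentylbenzoate | CCCCCc1c(Oc2cc(OC)cc(C(=O)SCC)c2C(=O)OC)c(OCc2ccccc2)cc(OCc2ccccc2)c1C(=O)OCc1ccccc1
F0 | step 7 | none | none
F5 | step 8 | hept-1-yn-3-one | CCCCC(=O)C#C
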